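Core numbering: C1 is the prenylated bridgehead beside C8 (CMe2), C5 the lavandulyl bridgehead, C9 the bridging ketone. Ring A is C1–C5 plus C9, and ring B is C5–C9 plus C1. Cutting C9–C1 and C4–C5 unfolds both rings into one chain, C9–C5–C6–C7–C8–C1–C2–C3–C4. The key step refolds it in one operation: the C1 enolate acylates on the C9 ester, then the resulting C5 enolate adds to C4. It exploits that both bridgeheads are alpha-carbons of C9 and that C2–C3–C4 is a 1,3-dicarbonyl unit. The precursor is an acyclic keto ester whose C2–C4 end is an ethoxy-ynone. Its C7 stereocentre directs both quaternary bridgeheads.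

Key step: step 15

Assumption: the C2–C3–C4 triketone of the target is a set of rapidly interconverting enol tautomers, so hydrolysis of the C4 vinylogous ester delivers the drawn C4-enol form.

Step 1
Reactants: 1 (R)-4-benzyl-1,3-oxazolidin-2-one; 2 3-methylbut-2-enoyl chloride
Product: 3 (R)-4-benzyl-3-(3-methylbut-2-enoyl)-1,3-oxazolidin-2-one
Conditions: n-BuLi, THF, −78 °C; then 2, −78 → 0 °C
Reagents that add atoms: 3-methylbut-2-enoyl chloride (2), CC(C)=CC(=O)Cl
Why: N-acylation of the lithiated auxiliary with an acid chloride is a standard imide formation and creates no stereocentre.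

Step 2
Reactants: 3 imide; 4 1-bromo-3-methylbut-2-ene (prenyl bromide)
Product: 5 (R)-4-benzyl-3-[(2R)-5-methyl-2-(prop-1-en-2-yl)hex-4-enoyl]-1,3-oxazolidin-2-one
Conditions: NaN(SiMe3)2, THF, −78 °C; then 4, −78 → −30 °C
Reagents that add atoms: prenyl bromide (4), CC(C)=CCBr
Why: Deconjugative Evans asymmetric alkylation, in which gamma-deprotonation gives the chelated Z-dienolate and alkylation at the alpha-carbon anti to the benzyl group sets the lavandulyl stereocentre (2R here) and shifts the alkene into the isopropenyl position.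

Step 3
Reactants: 5 alkylated imide
Product: 6 (R)-lavandulol, (2R)-5-methyl-2-(prop-1-en-2-yl)hex-4-en-1-ol
Conditions: LiBH4, H2O (1 equiv), Et2O, 0 °C
Reagents that add atoms: none
Why: Reductive cleavage of an N-acyl oxazolidinone by borohydride gives the primary alcohol without enolising the alpha-stereocentre and returns the auxiliary.

Step 4
Reactants: 6 (R)-lavandulol
Product: 7 (R)-lavandulyl iodide, (2R)-1-iodo-5-methyl-2-(prop-1-en-2-yl)hex-4-ene
Conditions: I2, PPh3, imidazole, CH2Cl2, 0 °C
Reagents that add atoms: iodine, II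
Why: Appel-type iodination displaces the activated primary oxygen by SN2 at CH2, so the neighbouring stereocentre is untouched.

Step 5
Reactants: 7 (R)-lavandulyl iodide; 8 trimethyl phosphonoacetate
Product: 9 methyl (4S)-2-(dimethoxyphosphoryl)-7-methyl-4-(prop-1-en-2-yl)oct-6-enoate (C2 epimers)
Conditions: NaH, DMF, 0 → 60 °C
Reagents that add atoms: trimethyl phosphonoacetate (8), COC(=O)CP(=O)(OC)OC
Why: Alkylation of the soft, stabilised phosphonoacetate carbanion favours SN2 over E2 on the beta-branched iodide, and the new phosphonate-bearing centre is a mixture that is erased in step 10.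

Step 6
Reactants: 10 3,3-dimethylpentanedioic acid; 11 (S)-4-benzyl-1,3-oxazolidin-2-one
Product: 13 1,5-bis[(S)-4-benzyl-2-oxo-1,3-oxazolidin-3-yl]-3,3-dimethylpentane-1,5-dione, via 3,3-dimethylglutaryl dichloride 12 (not isolated)
Conditions: SOCl2, cat. DMF, reflux, evaporate; then 11 (2 equiv), n-BuLi, THF, −78 → 0 °C
Reagents that add atoms: (S)-4-benzyl-1,3-oxazolidin-2-one (11), O=C1N[C@@H](Cc2ccccc2)CO1
Why: Acid chloride formation followed by double N-acylation of the lithiated auxiliary gives the symmetric bis-imide and creates no new stereocentre.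

Step 7
Reactants: 13 bis-imide; 4 prenyl bromide
Product: 14 (2S,4S)-1,5-bis[(S)-4-benzyl-2-oxo-1,3-oxazolidin-3-yl]-3,3-dimethyl-2,4-bis(3-methylbut-2-enyl)pentane-1,5-dione
Conditions: NaN(SiMe3)2 (2.3 equiv), THF, −78 °C; then 4 (excess), −78 → −20 °C
Reagents that add atoms: prenyl bromide (4), CC(C)=CCBr
Why: Twofold Evans asymmetric alkylation, in which each chelated Z-enolate is attacked anti to its benzyl group, gives the C2-symmetric (S,S) product; one centre becomes C7 and the other (future C1) is planarised later.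

Step 8
Reactants: 14 dialkylated bis-imide
Product: 16 (3S,5S)-4,4-dimethyl-3,5-bis(3-methylbut-2-enyl)oxan-2-one, via hydroxy imide 15 (not isolated)
Conditions: LiBH4 (1 equiv), MeOH (1 equiv), THF, 0 °C
Reagents that add atoms: none
Why: Borohydride reduction of one of the two homotopic imides, followed by gem-dimethyl-accelerated lactonisation that expels the second auxiliary, differentiates the chain ends without touching either stereocentre.

Step 9
Reactants: 16 lactone
Product: 17 (3S,5S)-4,4-dimethyl-3,5-bis(3-methylbut-2-enyl)oxan-2-ol (lactol, anomers)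
Conditions: i-Bu2AlH (1.1 equiv), CH2Cl2, −78 °C
Reagents that add atoms: none
Why: Partial reduction of a lactone stops at the aluminium hemiacetal at low temperature, and the anomeric centre is an inconsequential mixture.

Step 10
Reactants: 17 lactol; 9 phosphonate
Product: 18 methyl (4R,6S)-7-hydroxy-5,5-dimethyl-4,6-bis(3-methylbut-2-enyl)-2-[(2S)-5-methyl-2-(prop-1-en-2-yl)hex-4-enyl]hept-2-enoate (E/Z mixture)
Conditions: 9, LiCl, DBU, MeCN, 0 °C → rt
Reagents that add atoms: phosphonate 9, C=C(C)[C@@H](CC=C(C)C)CC(C(=O)OC)P(=O)(OC)OC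
Why: Horner–Wadsworth–Emmons olefination under Masamune–Roush conditions traps the hydroxy-aldehyde tautomer of the lactol to form C5=C6; the mild base protects the alpha-stereocentre C7, and the alkene geometry is irrelevant.

Step 11
Reactants: 18 enoate
Product: 19 methyl (4R,6S)-7-hydroxy-5,5-dimethyl-4,6-bis(3-methylbut-2-enyl)-2-[(2S)-5-methyl-2-(prop-1-en-2-yl)hex-4-enyl]heptanoate (C2 epimers)
Conditions: Mg turnings, MeOH, 0 °C → rt
Reagents that add atoms: none
Why: Dissolving-metal conjugate reduction by Mg/MeOH reduces only the ester-conjugated alkene and leaves the isolated alkenes, and the new C5 centre is a mixture that the key step planarises.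

Step 12
Reactants: 19 hydroxy ester
Product: 20 methyl (4R,6S)-5,5-dimethyl-4,6-bis(3-methylbut-2-enyl)-2-[(2S)-5-methyl-2-(prop-1-en-2-yl)hex-4-enyl]-7-oxoheptanoate
Conditions: TEMPO (cat.), PhI(OAc)2, CH2Cl2, rt
Reagents that add atoms: none
Why: Oxoammonium-mediated oxidation takes the primary alcohol to the aldehyde (future C2) without affecting the trisubstituted alkenes or the ester.

Step 13
Reactants: 20 aldehyde; 21 ethoxyacetylene
Product: 22 methyl (4R,6S)-9-ethoxy-7-hydroxy-5,5-dimethyl-4,6-bis(3-methylbut-2-enyl)-2-[(2S)-5-methyl-2-(prop-1-en-2-yl)hex-4-enyl]non-8-ynoate (carbinol epimers)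
Conditions: 21, n-BuLi, THF, −78 °C; then 20, −78 °C
Reagents that add atoms: ethoxyacetylene (21), C#COCC
Why: 1,2-Addition of the slim lithium acetylide is much faster at the aldehyde than at the branched methyl ester at −78 °C, and the carbinol centre is removed in step 14.

Step 14
Reactants: 22 propargylic alcohol
Product: 23 methyl (4R,6S)-9-ethoxy-5,5-dimethyl-4,6-bis(3-methylbut-2-enyl)-2-[(2S)-5-methyl-2-(prop-1-en-2-yl)hex-4-enyl]-7-oxonon-8-ynoate
Conditions: MnO2, CH2Cl2, rt
Reagents that add atoms: none
Why: Neutral MnO2 oxidation of the activated propargylic alcohol gives the ethoxy-ynone and avoids the acid that would trigger Meyer–Schuster rearrangement.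

Step 15
Reactants: 23 ynone ester
Product: 25 (1S,5R,7R)-4-ethoxy-8,8-dimethyl-1,7-bis(3-methylbut-2-enyl)-5-[(2S)-5-methyl-2-(prop-1-en-2-yl)hex-4-enyl]bicyclo[3.3.1]non-3-ene-2,9-dione, via cyclohexanone 24 (not isolated)
Conditions: LiN(SiMe3)2 (2.2 equiv), THF (0.005 M), −78 → 0 °C
Reagents that add atoms: none
Why: Proposed new method: LiN(SiMe3)2 removes the most acidic proton (C1–H, alpha to the ynone carbonyl C2), the lithium enolate acylates on the C9 methyl ester (Dieckmann condensation, 6-(enolexo)-exo-trig, closes ring B and makes C9–C1), further base enolises the new C9 ketone toward C5, its only alpha-hydrogen, and this enolate adds to C4 of the ethoxy-ynone (intramolecular Michael addition, 6-endo-dig, closes ring A and makes C4–C5) before C3 is protonated to the vinylogous ester. The closest known reaction types are domino Dieckmann cyclisations of open-chain keto diesters to bicyclo[3.3.1]nonane-2,4,9-triones and 6-endo-dig carbocyclisations of cyclohexanone enol derivatives onto alkynes; new is their union through an ethoxy-ynone, a dehydrated beta-keto ester that has no acidic C3–H to consume base and whose Michael step is irreversible. C1 is controlled by a lithium-chelated chair transition state (enolate oxygen and ester carbonyl on one lithium, Zimmerman–Traxler type) fused to the chair of the nascent ring B, which places the C2 acyl arm equatorial and the C1 prenyl axial, so the preset C7 prenyl must sit equatorial to escape a syn-diaxial clash and ends cis to the acyl arm (7-endo series). C5 is controlled by C1, because the C5 enolate can reach C4 only on the ring face that carries the acyl arm (1,3-diaxial bridging through a boat-like ring B), and the C1 and C5 epimers of 23 converge since both centres are planarised. The step needs C1–H over C5–H deprotonation, secured by the ketone/ester acidity gap; C- over O-attack on the ynone, secured because the O-adduct is a ketene acetal that can revert while the C-adduct cannot; and cyclisation over oligomerisation, secured by high dilution and the gem-dimethyl group at C8.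

Step 16
Reactants: 25 bicyclic vinylogous ester; 26 3-acetoxybenzoyl chloride
Product: 27 (1R,5R,7R)-3-(3-acetoxybenzoyl)-4-ethoxy-8,8-dimethyl-1,7-bis(3-methylbut-2-enyl)-5-[(2S)-5-methyl-2-(prop-1-en-2-yl)hex-4-enyl]bicyclo[3.3.1]non-3-ene-2,9-dione
Conditions: lithium 2,2,6,6-tetramethylpiperidide, THF, −78 °C; then 26 (excess), −78 °C
Reagents that add atoms: 3-acetoxybenzoyl chloride (26), CC(=O)Oc1cccc(C(=O)Cl)c1
Why: Alpha-lithiation of the vinylogous ester at C3–H, the only acidic position since both bridgeheads are quaternary, followed by C-acylation with the acid chloride installs the aroyl group without touching a stereocentre.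

Step 17
Reactants: 27 aroylated vinylogous ester
Product: 28 target, (1R,5R,7R)-4-hydroxy-3-(3-hydroxybenzoyl)-8,8-dimethyl-1,7-bis(3-methylbut-2-enyl)-5-[(2S)-5-methyl-2-(prop-1-en-2-yl)hex-4-enyl]bicyclo[3.3.1]non-3-ene-2,9-dione
Conditions: LiOH, 1,4-dioxane/H2O, 90 °C; then cold dilute HCl
Reagents that add atoms: water, O
Why: Hydroxide adds to C4 of the doubly activated vinylogous ester and expels ethoxide (addition–elimination) while the aryl acetate is saponified, and none of the four stereocentres carries an exchangeable proton.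

Compound list
1 | (R)-4-benzyl-1,3-oxazolidin-2-one | O=C1N[C@H](Cc2ccccc2)CO1 | starting material
2 | 3-methylbut-2-enoyl chloride | CC(C)=CC(=O)Cl | starting material
3 | (R)-4-benzyl-3-(3-methylbut-2-enoyl)-1,3-oxazolidin-2-one | CC(C)=CC(=O)N1[C@H](Cc2ccccc2)COC1=O | intermediate
4 | 1-bromo-3-methylbut-2-ene (prenyl bromide) | CC(C)=CCBr | starting material
5 | (R)-4-benzyl-3-[(2R)-5-methyl-2-(prop-1-en-2-yl)hex-4-enoyl]-1,3-oxazolidin-2-one | C=C(C)[C@@H](CC=C(C)C)C(=O)N1[C@H](Cc2ccccc2)COC1=O | intermediate
6 | (R)-lavandulol | C=C(C)[C@@H](CC=C(C)C)CO | intermediate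
7 | (R)-lavandulyl iodide | C=C(C)[C@@H](CC=C(C)C)CI | intermediate
8 | trimethyl phosphonoacetate | COC(=O)CP(=O)(OC)OC | starting material
9 | methyl (4S)-2-(dimethoxyphosphoryl)-7-methyl-4-(prop-1-en-2-yl)oct-6-enoate (C2 epimers) | C=C(C)[C@@H](CC=C(C)C)CC(C(=O)OC)P(=O)(OC)OC | intermediate
10 | 3,3-dimethylpentanedioic acid | CC(C)(CC(=O)O)CC(=O)O | starting material
11 | (S)-4-benzyl-1,3-oxazolidin-2-one | O=C1N[C@@H](Cc2ccccc2)CO1 | starting material
12 | 3,3-dimethylglutaryl dichloride | CC(C)(CC(=O)Cl)CC(=O)Cl | intermediate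
13 | 1,5-bis[(S)-4-benzyl-2-oxo-1,3-oxazolidin-3-yl]-3,3-dimethylpentane-1,5-dione | CC(C)(CC(=O)N1[C@@H](Cc2ccccc2)COC1=O)CC(=O)N1[C@@H](Cc2ccccc2)COC1=O | intermediate
14 | (2S,4S)-diprenylated bis-imide | O=C([C@@H](CC=C(C)C)C(C)(C)[C@H](CC=C(C)C)C(=O)N1[C@@H](Cc2ccccc2)COC1=O)N1[C@@H](Cc2ccccc2)COC1=O | intermediate
15 | (S)-4-benzyl-3-[(2S,4S)-5-hydroxy-3,3-dimethyl-2,4-bis(3-methylbut-2-enyl)pentanoyl]-1,3-oxazolidin-2-one | O=C([C@@H](CC=C(C)C)C(C)(C)[C@H](CC=C(C)C)CO)N1[C@@H](Cc2ccccc2)COC1=O | intermediate
16 | (3S,5S)-4,4-dimethyl-3,5-bis(3-methylbut-2-enyl)oxan-2-one | O=C1[C@@H](CC=C(C)C)C(C)(C)[C@H](CC=C(C)C)CO1 | intermediate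
17 | (3S,5S)-4,4-dimethyl-3,5-bis(3-methylbut-2-enyl)oxan-2-ol (anomers) | OC1[C@@H](CC=C(C)C)C(C)(C)[C@H](CC=C(C)C)CO1 | intermediate
18 | hydroxy enoate (4R,6S; E/Z mixture) | C=C(C)[C@@H](CC=C(C)C)CC(C(=O)OC)=C[C@@H](CC=C(C)C)C(C)(C)[C@H](CC=C(C)C)CO | intermediate
19 | hydroxy ester (4R,6S; C2 epimers) | C=C(C)[C@@H](CC=C(C)C)CC(C(=O)OC)C[C@@H](CC=C(C)C)C(C)(C)[C@H](CC=C(C)C)CO | intermediate
20 | aldehyde ester (4R,6S) | C=C(C)[C@@H](CC=C(C)C)CC(C(=O)OC)C[C@@H](CC=C(C)C)C(C)(C)[C@H](CC=C(C)C)C=O | intermediate
21 | ethoxyacetylene | C#COCC | starting material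
22 | ethoxypropargylic alcohol (carbinol epimers) | C=C(C)[C@@H](CC=C(C)C)CC(C(=O)OC)C[C@@H](CC=C(C)C)C(C)(C)[C@H](CC=C(C)C)C(O)C#COCC | intermediate
23 | ethoxy-ynone ester (key-step precursor) | C=C(C)[C@@H](CC=C(C)C)CC(C(=O)OC)C[C@@H](CC=C(C)C)C(C)(C)[C@H](CC=C(C)C)C(=O)C#COCC | intermediate
24 | 2-(3-ethoxyprop-2-ynoyl)-3,3-dimethyl-2,4-bis(3-methylbut-2-enyl)-6-[(2S)-lavandulyl]cyclohexan-1-one, acyl arm cis to the C4 prenyl group, C6 epimers | C=C(C)[C@@H](CC=C(C)C)CC1C[C@@H](CC=C(C)C)C(C)(C)[C@@](CC=C(C)C)(C(=O)C#COCC)C1=O | intermediate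
25 | (1S,5R,7R)-4-ethoxy bicyclic vinylogous ester | C=C(C)[C@@H](CC=C(C)C)C[C@@]12C[C@@H](CC=C(C)C)C(C)(C)[C@@](CC=C(C)C)(C(=O)C=C1OCC)C2=O | intermediate
26 | 3-acetoxybenzoyl chloride | CC(=O)Oc1cccc(C(=O)Cl)c1 | starting material
27 | (1R,5R,7R)-3-(3-acetoxybenzoyl)-4-ethoxy bicyclic dione | C=C(C)[C@@H](CC=C(C)C)C[C@@]12C[C@@H](CC=C(C)C)C(C)(C)[C@@](CC=C(C)C)(C(=O)C(C(=O)c3cccc(OC(C)=O)c3)=C1OCC)C2=O | intermediate
28 | CNP0103487.1 | C=C(C)[C@@H](CC=C(C)C)C[C@@]12C[C@@H](CC=C(C)C)C(C)(C)[C@@](CC=C(C)C)(C(=O)C(C(=O)c3cccc(O)c3)=C1O)C2=O | target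

Total step count: 17. Longest linear sequence: 13 (steps 1–5, then 10–17). The other branch (steps 6–9, then 10–17) has 12 steps.

Steps most likely to fail

1. Step 15.
- What may go wrong: retro-Claisen reopening of ring B by lithium methoxide could erode the facial control at C1. The C5 ester enolate could attack the C2 carbonyl in a competing aldol. The C9 enolate could attack the ynone through oxygen. The second closure could stall because ring B must reach a boat.
- Fallback (from 23, back at 25; known chemistry): the two closures are separated. 23 is treated with one equivalent of LiN(SiMe3)2 and quenched cold, so that cyclohexanone 24 is isolated. TBSOTf/Et3N converts 24 into the C5=C9 tert-butyldimethylsilyl enol ether F1. Catalytic [(t-Bu)2(biphenyl-2-yl)P]Au(NCMe)SbF6 (monovalent gold) in acetone then effects the established 6-endo-dig carbocyclisation of a silyl enol ether onto an alkyne to give 25.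

2. Step 10.
- What may go wrong: the hindered aldehyde tautomer may olefinate slowly with the alpha-branched phosphonate. The base could epimerise C7. The freed hydroxyl could close onto the enoate by oxa-Michael addition.
- Fallback (from 17, back at 19): the side chain is attached after the olefination instead of with it. Neutral Wittig olefination with methyl (triphenylphosphoranylidene)acetate gives the unbranched (E)-hydroxy enoate F2. Mg/MeOH gives the hydroxy ester F3. Its alkoxide/ester-enolate dianion (two equivalents of LiN(i-Pr)2) is alkylated at −78 °C by (R)-lavandulyl triflate F4, made from 6 with Tf2O and 2,6-lutidine.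

3. Step 8.
- What may go wrong: the lactone may be over-reduced, or hydride may attack the ring carbonyl of the hindered imide and open the auxiliary.
- Fallback (from 14, back at 16): both imides are reduced exhaustively with LiAlH4 to the C2-symmetric diol F5. Because its hydroxyl groups are homotopic, TEMPO/PhI(OAc)2 oxidative lactonisation gives 16 without any selectivity question.

Further compounds
F1 | step 15 | tert-butyldimethylsilyl enol ether (C5=C9) of cyclohexanone 24 | C=C(C)[C@@H](CC=C(C)C)CC=1C[C@@H](CC=C(C)C)C(C)(C)[C@@](CC=C(C)C)(C(=O)C#COCC)C=1O[Si](C)(C)C(C)(C)C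
F2 | step 10 | methyl (2E,4R,6S)-7-hydroxy-5,5-dimethyl-4,6-bis(3-methylbut-2-enyl)hept-2-enoate | COC(=O)/C=C/[C@@H](CC=C(C)C)C(C)(C)[C@H](CC=C(C)C)CO
F3 | step 10 | methyl (4S,6S)-7-hydroxy-5,5-dimethyl-4,6-bis(3-methylbut-2-enyl)heptanoate | COC(=O)CC[C@@H](CC=C(C)C)C(C)(C)[C@H](CC=C(C)C)CO
F4 | step 10 | (2R)-5-methyl-2-(prop-1-en-2-yl)hex-4-enyl trifluoromethanesulfonate | C=C(C)[C@@H](CC=C(C)C)COS(=O)(=O)C(F)(F)F
F5 | step 8 | (2S,4S)-3,3-dimethyl-2,4-bis(3-methylbut-2-enyl)pentane-1,5-diol | OC[C@@H](CC=C(C)C)C(C)(C)[C@H](CC=C(C)C)CO
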